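**Retrosynthetic overview**
1. Target 26 ⇐ C3 oxidation of macrocyclic alcohol 25 ⇐ intramolecular Nozaki–Hiyama–Kishi closure (C3–C4) of Z-vinyl iodide/epoxy aldehyde 23; the ten-membered ring is closed last.
2. 23 ⇐ 21 (C8 isobutyrate by Mitsunobu inversion) ⇐ 20 ⇐ Zn-Barbier union (C7–C8) of bromomethyl butenolide 18 (West) with β-hydroxy aldehyde 9 (East), which sets C7/C8 and the exo-methylene lactone.
3. West 18 (C4–C7, C11–C13, C15): butenolide by RCM of the 2-(bromomethyl)acrylate of dienol 15; C6 by Sharpless kinetic resolution; Z-vinyl iodide from but-2-yn-1-ol.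
4. East 9 (C1–C3, C8–C10, C14): C10 from (S)-2-methylglycidol; trans-C1/C2 epoxide by Sharpless epoxidation; C8 aldehyde by ozonolysis.
5. Ring order: γ-lactone (step 12) and oxirane (step 4) in separate fragments, then the ten-membered carbocycle (step 17).

Assumption: germacrane numbering (C1–C15) is used in the comments; CIP descriptors at C2, C6 and C7 change along the route only because substituent priorities change (CH2O→CHO→C=O, I→C), not the geometry.

**East fragment**

Step 1
Reactants: 1 (S)-2-methylglycidol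
Product: 2 (2R)-2-methylpent-4-ene-1,2-diol
Conditions: CH2=CHMgBr (2.5 equiv), CuI (10 mol%), THF, −30 → 0 °C; aq NH4Cl
Reagents that add atoms: vinylmagnesium bromide, C=C[Mg]Br
Why: Cu-catalysed Grignard opening (SN2) of the epoxide at its unsubstituted CH2 installs C8 as a vinyl group while no bond to the quaternary carbinol carbon (future C10) is broken, so its configuration is carried over from the chiral pool (descriptor S→R by CIP only).

Step 2
Reactants: 2 (2R)-2-methylpent-4-ene-1,2-diol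
Product: 4 ethyl (2E,4R)-4-hydroxy-4-methylhepta-2,6-dienoate, via hydroxy-aldehyde 3 (not isolated)
Conditions: (COCl)2, DMSO, CH2Cl2, −78 °C; Et3N; then Ph3P=CHCO2Et, −78 °C → rt
Reagents that add atoms: ethyl (triphenylphosphoranylidene)acetate, CCOC(=O)C=P(c1ccccc1)(c1ccccc1)c1ccccc1
Why: Swern oxidation can only touch the primary alcohol and the labile α-hydroxy aldehyde is trapped in the same flask by a Wittig olefination with a stabilised ylide, which gives the E-enoate (future C1–C2–C3 unit) without affecting C10.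

Step 3
Reactants: 4 ethyl (2E,4R)-4-hydroxy-4-methylhepta-2,6-dienoate
Product: 5 (2E,4R)-4-methylhepta-2,6-diene-1,4-diol
Conditions: DIBAL-H (3.5 equiv), CH2Cl2, −78 → 0 °C; Rochelle salt
Reagents that add atoms: none
Why: DIBAL-H 1,2-reduction of the α,β-unsaturated ester gives the primary E-allylic alcohol needed to direct the epoxidation; both alkenes and C10 are untouched.

Step 4
Reactants: 5 (2E,4R)-4-methylhepta-2,6-diene-1,4-diol
Product: 6 (2R)-2-[(2R,3S)-3-(hydroxymethyl)oxiran-2-yl]pent-4-en-2-ol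
Conditions: Ti(OiPr)4, L-(+)-DET, TBHP, 4 Å MS, CH2Cl2, −20 °C
Reagents that add atoms: tert-butyl hydroperoxide, CC(C)(C)OO
Why: Sharpless asymmetric epoxidation of the primary E-allylic alcohol: the Ti/L-(+)-tartrate complex delivers oxygen to one alkene face under reagent control (as for E-2-alken-1-ols giving 2S-epoxy alcohols), setting C2 (S at this stage) and C1 (R) as a trans-epoxide, while the isolated terminal alkene does not react.

Step 5
Reactants: 6 (2R)-2-[(2R,3S)-3-(hydroxymethyl)oxiran-2-yl]pent-4-en-2-ol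
Product: 7 (2R)-2-[(2R,3S)-3-({[tert-butyl(dimethyl)silyl]oxy}methyl)oxiran-2-yl]pent-4-en-2-ol
Conditions: TBSCl, imidazole, CH2Cl2, 0 °C
Reagents that add atoms: tert-butyldimethylsilyl chloride, CC(C)(C)[Si](C)(C)Cl
Why: Silylation with TBSCl/imidazole is selective for the primary hydroxyl over the hindered tertiary one, masking C3–OH through the fragment union.

Step 6
Reactants: 7 (2R)-2-[(2R,3S)-3-({[tert-butyl(dimethyl)silyl]oxy}methyl)oxiran-2-yl]pent-4-en-2-ol
Product: 9 (3R)-3-[(2R,3S)-3-({[tert-butyl(dimethyl)silyl]oxy}methyl)oxiran-2-yl]-3-hydroxybutanal, via ozonide 8 (not isolated)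
Conditions: O3, CH2Cl2, −78 °C; then PPh3, −78 °C → rt; used crude
Reagents that add atoms: ozone, [O-][O+]=O
Why: Ozonolysis with reductive work-up cleaves the only remaining alkene to the C8 aldehyde under neutral conditions that spare the epoxide, silyl ether and β-hydroxyl.

**West fragment**

Step 7
Reactants: 10 but-2-yn-1-ol
Product: 12 (2Z)-3-iodobut-2-en-1-ol, via vinylalanate 11 (not isolated)
Conditions: Red-Al (1.5 equiv), THF, 0 °C → rt; then I2, THF, −78 °C
Reagents that add atoms: iodine, II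
Why: Hydroxyl-directed trans-hydroalumination of the propargylic alcohol puts aluminium on C3 inside a five-membered alkoxyalanate and iodinolysis with retention gives the Z-vinyl iodide (I cis to CH2OH), which fixes the C4=C5 geometry of the target.

Step 8
Reactants: 12 (2Z)-3-iodobut-2-en-1-ol
Product: 13 (2Z)-3-iodobut-2-enal
Conditions: MnO2 (15 equiv), CH2Cl2, rt, dark
Reagents that add atoms: none
Why: MnO2 oxidises the allylic alcohol to the enal under neutral heterogeneous conditions, so the Z-geometry and the C–I bond survive.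

Step 9
Reactants: 13 (2Z)-3-iodobut-2-enal
Product: 14 rac-(4Z)-5-iodohexa-1,4-dien-3-ol
Conditions: CH2=CHMgBr, THF, −78 °C; aq NH4Cl
Reagents that add atoms: vinylmagnesium bromide, C=C[Mg]Br
Why: 1,2-Addition of the vinyl Grignard reagent to the enal at −78 °C (faster than I/Mg exchange) builds the C6 carbinol as a racemate that is resolved in the next step.

Step 10
Reactants: 14 rac-(4Z)-5-iodohexa-1,4-dien-3-ol
Product: 15 (3S,4Z)-5-iodohexa-1,4-dien-3-ol
Conditions: Ti(OiPr)4 (1.0 equiv), L-(+)-DIPT (1.2 equiv), TBHP (0.6 equiv), 4 Å MS, CH2Cl2, −20 °C, to ca. 55% conversion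
Reagents that add atoms: none
Why: Sharpless kinetic resolution: with L-(+)-DIPT the (R)-enantiomer is epoxidised at its vinyl group far faster than the (S)-enantiomer, whose only matched alkene is the electron-poor cis-substituted iodoalkene, so (S)-15 (C6 of the target) is recovered in high ee.

Step 11
Reactants: 15 (3S,4Z)-5-iodohexa-1,4-dien-3-ol; 16 2-(bromomethyl)prop-2-enoic acid
Product: 17 (3S,4Z)-5-iodohexa-1,4-dien-3-yl 2-(bromomethyl)prop-2-enoate
Conditions: DCC, DMAP (5 mol%), CH2Cl2, −20 → 0 °C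
Reagents that add atoms: none
Why: Steglich esterification acylates the secondary alcohol on oxygen without breaking the C6–O bond (retention), and low temperature with little DMAP keeps the allylic bromide intact.

Step 12
Reactants: 17 (3S,4Z)-5-iodohexa-1,4-dien-3-yl 2-(bromomethyl)prop-2-enoate
Product: 18 (5S)-3-(bromomethyl)-5-[(1Z)-2-iodoprop-1-en-1-yl]furan-2(5H)-one
Conditions: Hoveyda–Grubbs II (5 mol%), toluene (5 mM), 80 °C
Reagents that add atoms: none
Why: Ring-closing metathesis between the vinyl group and the 1,1-disubstituted acrylate alkene closes the butenolide with loss of ethene, while the trisubstituted iodoalkene is inert and the neutral phosphine-free conditions spare the allylic bromide and the base-sensitive C6–H.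

**Union and endgame**

Step 13
Reactants: 18 (5S)-3-(bromomethyl)-5-[(1Z)-2-iodoprop-1-en-1-yl]furan-2(5H)-one; 9 (3R)-3-[(2R,3S)-3-({[tert-butyl(dimethyl)silyl]oxy}methyl)oxiran-2-yl]-3-hydroxybutanal
Product: 20 (4R,5S)-4-{(1S,3R)-3-[(2R,3S)-3-({[tert-butyl(dimethyl)silyl]oxy}methyl)oxiran-2-yl]-1,3-dihydroxybutyl}-5-[(1Z)-2-iodoprop-1-en-1-yl]-3-methylideneoxolan-2-one, via allylzinc bromide 19 (not isolated)
Conditions: Zn dust, THF/sat. aq NH4Cl (2:1), 0 °C → rt
Reagents that add atoms: none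
Why: Zinc-mediated Barbier allylation: the allylzinc adds through its γ-carbon (C7) in a chair transition state, anti to the C6 substituent (trans-lactone, C7 R) and with the aldehyde chain equatorial, so the ring-locked E-allyl unit gives the anti C7/C8 adduct (C8 S, epimeric to the target on purpose) and the allylic shift creates the exo-methylene.

Step 14
Reactants: 20 (8S)-alcohol
Product: 21 (1R,3R)-3-[(2R,3S)-3-({[tert-butyl(dimethyl)silyl]oxy}methyl)oxiran-2-yl]-3-hydroxy-1-{(2S,3R)-2-[(1Z)-2-iodoprop-1-en-1-yl]-4-methylidene-5-oxooxolan-3-yl}butyl 2-methylpropanoate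
Conditions: iPrCO2H, PPh3, DIAD, toluene, 0 °C → rt
Reagents that add atoms: isobutyric acid, CC(C)C(=O)O
Why: Mitsunobu esterification displaces the activated secondary C8–OH by isobutyrate in an SN2 step with inversion (8S→8R, the target configuration), the tertiary C10–OH being too hindered to react.

Step 15
Reactants: 21 (8R)-isobutyrate TBS ether
Product: 22 (1R,3R)-3-hydroxy-3-[(2R,3S)-3-(hydroxymethyl)oxiran-2-yl]-1-{(2S,3R)-2-[(1Z)-2-iodoprop-1-en-1-yl]-4-methylidene-5-oxooxolan-3-yl}butyl 2-methylpropanoate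
Conditions: HF·pyridine, pyridine, THF, 0 °C → rt
Reagents that add atoms: none
Why: Buffered HF·pyridine cleaves the primary TBS ether by fluoride-driven desilylation without opening the epoxide or hydrolysing the ester and lactone.

Step 16
Reactants: 22 primary epoxy alcohol
Product: 23 (1R,3R)-3-[(2R,3R)-3-formyloxiran-2-yl]-3-hydroxy-1-{(2S,3R)-2-[(1Z)-2-iodoprop-1-en-1-yl]-4-methylidene-5-oxooxolan-3-yl}butyl 2-methylpropanoate
Conditions: Dess–Martin periodinane, pyridine, CH2Cl2, 0 °C → rt; used at once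
Reagents that add atoms: none
Why: Dess–Martin oxidation converts the primary epoxy alcohol to the epoxy aldehyde under buffered non-epimerising conditions and cannot oxidise the tertiary alcohol.

Step 17
Reactants: 23 epoxy aldehyde
Product: 25 (1R,2S,4Z,6R,7R,8R,10R)-1,2-epoxy-3,10-dihydroxygermacra-4,11(13)-dien-12,6-olid-8-yl 2-methylpropanoate (both C3 epimers), via alkenylchromium 24 (not isolated)
Conditions: CrCl2 (12 equiv), NiCl2 (5 mol%), DMSO/THF, rt, syringe-pump addition to 2 mM
Reagents that add atoms: none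
Why: Intramolecular Nozaki–Hiyama–Kishi reaction: Ni-catalysed formation of an alkenylchromium(III) species with retention of the Z-geometry and chemoselective addition to the aldehyde (ester, lactone, epoxide and free OH tolerated) closes the ten-membered ring under high dilution, pre-organised by the cis C4=C5 bond and the trans-lactone; the new C3 carbinol is a mixture that is erased by oxidation.

Step 18
Reactants: 25 macrocyclic allylic alcohol
Product: 26 (1R,2R,4Z,6R,7R,8R,10R)-1,2-epoxy-10-hydroxy-3-oxogermacra-4,11(13)-dien-12,6-olid-8-yl 2-methylpropanoate (target)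
Conditions: Dess–Martin periodinane, pyridine, CH2Cl2, 0 °C
Reagents that add atoms: none
Why: Dess–Martin oxidation of the secondary allylic alcohol gives the Z-enone without touching the tertiary C10–OH or epimerising C2, so both C3 epimers converge on the target.

**Compound list**

1 | (S)-2-methylglycidol, (2S)-(2-methyloxiran-2-yl)methanol | OC[C@@]1(C)CO1 | starting material
2 | (2R)-2-methylpent-4-ene-1,2-diol | OC[C@](C)(O)CC=C | intermediate
3 | (2R)-2-hydroxy-2-methylpent-4-enal | O=C[C@](C)(O)CC=C | intermediate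
4 | ethyl (2E,4R)-4-hydroxy-4-methylhepta-2,6-dienoate | CCOC(=O)/C=C/[C@](C)(O)CC=C | intermediate
5 | (2E,4R)-4-methylhepta-2,6-diene-1,4-diol | OC/C=C/[C@](C)(O)CC=C | intermediate
6 | (2R)-2-[(2R,3S)-3-(hydroxymethyl)oxiran-2-yl]pent-4-en-2-ol | OC[C@@H]1O[C@H]1[C@](C)(O)CC=C | intermediate
7 | (2R)-2-[(2R,3S)-3-({[tert-butyl(dimethyl)silyl]oxy}methyl)oxiran-2-yl]pent-4-en-2-ol | CC(C)(C)[Si](C)(C)OC[C@@H]1O[C@H]1[C@](C)(O)CC=C | intermediate
8 | ozonide of 7, (2R)-2-[(2R,3S)-3-({[tert-butyl(dimethyl)silyl]oxy}methyl)oxiran-2-yl]-1-(1,2,4-trioxolan-3-yl)propan-2-ol (trioxolane carbon unassigned) | CC(C)(C)[Si](C)(C)OC[C@@H]1O[C@H]1[C@](C)(O)CC2OCOO2 | intermediate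
9 | (3R)-3-[(2R,3S)-3-({[tert-butyl(dimethyl)silyl]oxy}methyl)oxiran-2-yl]-3-hydroxybutanal | CC(C)(C)[Si](C)(C)OC[C@@H]1O[C@H]1[C@](C)(O)CC=O | intermediate
10 | but-2-yn-1-ol | CC#CCO | starting material
11 | sodium 2,2-bis(2-methoxyethoxy)-3-methyl-2,5-dihydro-1,2-oxaluminol-2-uide (cyclic vinylalanate) | CC1=CCO[Al-]1(OCCOC)OCCOC.[Na+] | intermediate
12 | (2Z)-3-iodobut-2-en-1-ol | C/C(I)=C/CO | intermediate
13 | (2Z)-3-iodobut-2-enal | C/C(I)=C/C=O | intermediate
14 | rac-(4Z)-5-iodohexa-1,4-dien-3-ol | C=CC(O)/C=C(/C)I | intermediate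
15 | (3S,4Z)-5-iodohexa-1,4-dien-3-ol | C=C[C@H](O)/C=C(/C)I | intermediate
16 | 2-(bromomethyl)prop-2-enoic acid | C=C(CBr)C(=O)O | starting material
17 | (3S,4Z)-5-iodohexa-1,4-dien-3-yl 2-(bromomethyl)prop-2-enoate | C=C(CBr)C(=O)O[C@@H](C=C)/C=C(/C)I | intermediate
18 | (5S)-3-(bromomethyl)-5-[(1Z)-2-iodoprop-1-en-1-yl]furan-2(5H)-one | O=C1O[C@H](/C=C(/C)I)C=C1CBr | intermediate
19 | bromo{[(5S)-5-[(1Z)-2-iodoprop-1-en-1-yl]-2-oxo-2,5-dihydrofuran-3-yl]methyl}zinc | O=C1O[C@H](/C=C(/C)I)C=C1C[Zn]Br | intermediate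
20 | (4R,5S)-4-{(1S,3R)-3-[(2R,3S)-3-({[tert-butyl(dimethyl)silyl]oxy}methyl)oxiran-2-yl]-1,3-dihydroxybutyl}-5-[(1Z)-2-iodoprop-1-en-1-yl]-3-methylideneoxolan-2-one | C=C1C(=O)O[C@H](/C=C(/C)I)[C@H]1[C@@H](O)C[C@@](C)(O)[C@@H]2O[C@H]2CO[Si](C)(C)C(C)(C)C | intermediate
21 | (1R,3R)-3-[(2R,3S)-3-({[tert-butyl(dimethyl)silyl]oxy}methyl)oxiran-2-yl]-3-hydroxy-1-{(2S,3R)-2-[(1Z)-2-iodoprop-1-en-1-yl]-4-methylidene-5-oxooxolan-3-yl}butyl 2-methylpropanoate | C=C1C(=O)O[C@H](/C=C(/C)I)[C@H]1[C@H](OC(=O)C(C)C)C[C@@](C)(O)[C@@H]2O[C@H]2CO[Si](C)(C)C(C)(C)C | intermediate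
22 | (1R,3R)-3-hydroxy-3-[(2R,3S)-3-(hydroxymethyl)oxiran-2-yl]-1-{(2S,3R)-2-[(1Z)-2-iodoprop-1-en-1-yl]-4-methylidene-5-oxooxolan-3-yl}butyl 2-methylpropanoate | C=C1C(=O)O[C@H](/C=C(/C)I)[C@H]1[C@H](OC(=O)C(C)C)C[C@@](C)(O)[C@@H]2O[C@H]2CO | intermediate
23 | (1R,3R)-3-[(2R,3R)-3-formyloxiran-2-yl]-3-hydroxy-1-{(2S,3R)-2-[(1Z)-2-iodoprop-1-en-1-yl]-4-methylidene-5-oxooxolan-3-yl}butyl 2-methylpropanoate | C=C1C(=O)O[C@H](/C=C(/C)I)[C@H]1[C@H](OC(=O)C(C)C)C[C@@](C)(O)[C@@H]2O[C@H]2C=O | intermediate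
24 | alkenylchromium(III) dichloride from 23 (CrCl2 in place of I, Z retained) | C=C1C(=O)O[C@H](/C=C(/C)[Cr](Cl)Cl)[C@H]1[C@H](OC(=O)C(C)C)C[C@@](C)(O)[C@@H]2O[C@H]2C=O | intermediate
25 | (1R,2S,4Z,6R,7R,8R,10R)-1,2-epoxy-3,10-dihydroxygermacra-4,11(13)-dien-12,6-olid-8-yl 2-methylpropanoate, both C3 epimers | C=C1C(=O)O[C@@H]2/C=C(/C)C(O)[C@@H]3O[C@H]3[C@](C)(O)C[C@@H](OC(=O)C(C)C)[C@@H]12 | intermediate
26 | (1R,2R,4Z,6R,7R,8R,10R)-1,2-epoxy-10-hydroxy-3-oxogermacra-4,11(13)-dien-12,6-olid-8-yl 2-methylpropanoate (CNP0273626.1) | C=C1C(=O)O[C@@H]2/C=C(/C)C(=O)[C@@H]3O[C@H]3[C@](C)(O)C[C@@H](OC(=O)C(C)C)[C@@H]12 | target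

**Step count and risks**

Total step count: 18 (East 1–6, West 7–12, union and endgame 13–18).
Longest linear sequence: 12 steps (1–6 then 13–18, or 7–12 then 13–18), which is two thirds of the total.

Step 17 (NHK ring closure) is the most likely to fail: the ten-membered ring is strained and the α,β-epoxy aldehyde may not survive CrCl2 or may oligomerise. The fallback sets out from 22 and comes back at 26. It forms the same C3–C4 bond by an intramolecular Stille acylation, which gives the ketone directly. Pd(PPh3)4 and Me3SnSnMe3 in toluene at 80 °C exchange iodine for tin to give vinylstannane F5. Dess–Martin oxidation gives stannyl aldehyde F6 and Pinnick oxidation (NaClO2, NaH2PO4, 2-methyl-2-butene) gives stannyl acid F7. Ghosez's reagent (1-chloro-N,N,2-trimethylprop-1-en-1-amine) gives acid chloride F8, which is cyclised at high dilution with Pd2(dba)3 and tri(2-furyl)phosphine to 26.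

Step 14 (Mitsunobu inversion) is the second risk: the C8 carbinol is hindered, and elimination toward C7 or participation by the lactone carbonyl can compete. The fallback sets out from 20 and comes back at 21. ClCH2SO2Cl and pyridine in CH2Cl2 at 0 °C give chloromethanesulfonate F4 with retention. Caesium isobutyrate and 18-crown-6 in toluene at 60 °C then displace it by SN2 with inversion to give 21.

Step 12 (RCM) is the third risk: the allylic bromide can deactivate the ruthenium catalyst and the α-substituted acrylate is a reluctant partner. The fallback sets out from 15 and comes back at 18; it introduces C13 as a hydroxymethyl group before metathesis and brominates last, which also removes the bromide from step 11. Acryloyl chloride and iPr2NEt give acrylate F1. A DABCO-catalysed Morita–Baylis–Hillman reaction with aqueous formaldehyde in dioxane gives 2-(hydroxymethyl)acrylate F2. RCM with Hoveyda–Grubbs II gives hydroxymethyl butenolide F3. Appel bromination (CBr4, PPh3, CH2Cl2, 0 °C, neutral) gives 18.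

**Further compounds**

F1 | step 12 | (3S,4Z)-5-iodohexa-1,4-dien-3-yl prop-2-enoate | C=CC(=O)O[C@@H](C=C)/C=C(/C)I
F2 | step 12 | (3S,4Z)-5-iodohexa-1,4-dien-3-yl 2-(hydroxymethyl)prop-2-enoate | C=C(CO)C(=O)O[C@@H](C=C)/C=C(/C)I
F3 | step 12 | (5S)-3-(hydroxymethyl)-5-[(1Z)-2-iodoprop-1-en-1-yl]furan-2(5H)-one | O=C1O[C@H](/C=C(/C)I)C=C1CO
F4 | step 14 | C8 chloromethanesulfonate of 20 (configuration as in 20) | C=C1C(=O)O[C@H](/C=C(/C)I)[C@H]1[C@@H](OS(=O)(=O)CCl)C[C@@](C)(O)[C@@H]2O[C@H]2CO[Si](C)(C)C(C)(C)C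
F5 | step 17 | trimethylstannyl analogue of 22 (SnMe3 in place of I) | C=C1C(=O)O[C@H](/C=C(/C)[Sn](C)(C)C)[C@H]1[C@H](OC(=O)C(C)C)C[C@@](C)(O)[C@@H]2O[C@H]2CO
F6 | step 17 | trimethylstannyl analogue of 23 (epoxy aldehyde) | C=C1C(=O)O[C@H](/C=C(/C)[Sn](C)(C)C)[C@H]1[C@H](OC(=O)C(C)C)C[C@@](C)(O)[C@@H]2O[C@H]2C=O
F7 | step 17 | corresponding oxirane-2-carboxylic acid (C3 acid, SnMe3 at C4) | C=C1C(=O)O[C@H](/C=C(/C)[Sn](C)(C)C)[C@H]1[C@H](OC(=O)C(C)C)C[C@@](C)(O)[C@@H]2O[C@H]2C(=O)O
F8 | step 17 | corresponding oxirane-2-carbonyl chloride (C3 acid chloride, SnMe3 at C4) | C=C1C(=O)O[C@H](/C=C(/C)[Sn](C)(C)C)[C@H]1[C@H](OC(=O)C(C)C)C[C@@](C)(O)[C@@H]2O[C@H]2C(=O)Cl
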